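**Strategy.** The route rests on disconnecting C4–C4a of the lower chromone (the 7‑hydroxy‑8‑aryloxy unit), so that its pyranone ring is closed by intramolecular Friedel–Crafts acylation. The key step exploits the 1,2,3‑trioxygenated benzo ring of that unit: C8 carries the diaryl‑ether oxygen, so C4a is the only carbon ortho to O1, and it lies para to the C7 oxygen. In one operation an acid‑labile ester is unmasked and the acylium closes the ring, delivering the complete isoflavone with an aryl bromide handle for the later biaryl coupling. The precursor is a tert‑butyl 3‑aryloxy‑2‑(4‑methoxyphenyl)acrylate whose aryloxy ring already holds the 4‑bromophenoxy group and the C7 oxygen as a methyl ether.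

Key step: step 7

Remark: the target has no stereocentre or stereogenic axis, so no enantiocontrol is needed; the only stereo‑elements on the way are C=C geometries.
Remark: 9 and 10 are drawn as E isomers (chlorine or aryloxy trans to the ester), the geometry expected from addition–elimination through a stabilised carbanion; a Z isomer is equally usable, because the geometry equilibrates in the acid of step 7 and only the Z form can close.
Remark: the oxygen that becomes O7 is carried as a methyl ether from step 1 on, so that no pair of equivalent hydroxyls has to be mono‑functionalised, no free phenol meets the acylating medium, and no later O‑methylation is needed.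

**Step 1**
Reactants: 1 2‑fluoro‑3‑methoxybenzaldehyde; 2 4‑bromophenol
Product: 3 2‑(4‑bromophenoxy)‑3‑methoxybenzaldehyde
Conditions: K2CO3, DMF, 110 °C
Reagents that add atoms: none
Why: SNAr, in which the ortho formyl group activates the C–F bond towards the phenoxide of 2 while the aryl bromide is inert, should give the 2‑aryloxybenzaldehyde.

**Step 2**
Reactants: 3 2‑(4‑bromophenoxy)‑3‑methoxybenzaldehyde
Product: 5 2‑(4‑bromophenoxy)‑3‑methoxyphenol, via aryl formate 4 (not isolated)
Conditions: mCPBA, CH2Cl2, rt; then K2CO3 (cat.), MeOH, rt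
Reagents that add atoms: mCPBA (3‑chloroperoxybenzoic acid), O=C(OO)c1cccc(Cl)c1
Why: Baeyer–Villiger (Dakin‑type) oxidation, in which the ortho‑oxygenated aryl group migrates in preference to hydride, followed by methanolysis of the formate, should place the free hydroxyl exactly at the former formyl carbon.

**Step 3**
Reactants: 6 4‑methoxyphenylacetic acid
Product: 7 tert‑butyl 2‑(4‑methoxyphenyl)acetate
Conditions: tert‑butyl 2,2,2‑trichloroacetimidate, BF3·OEt2 (cat.), CH2Cl2/cyclohexane, rt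
Reagents that add atoms: tert‑butyl 2,2,2‑trichloroacetimidate, CC(C)(C)OC(=N)C(Cl)(Cl)Cl
Why: Acid‑catalysed O‑alkylation of the carboxylic acid by the imidate is a mild tert‑butyl ester formation that leaves the anisole ring untouched.

**Step 4**
Reactants: 7 tert‑butyl 2‑(4‑methoxyphenyl)acetate
Product: 8 tert‑butyl (Z)‑3‑hydroxy‑2‑(4‑methoxyphenyl)acrylate (enol form of the α‑formyl ester)
Conditions: NaH, HCO2Et, THF, 0 °C to rt; cold dilute HCl to pH 4
Reagents that add atoms: ethyl formate, CCOC=O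
Why: Crossed Claisen condensation (formylation) of the ester enolate is driven by deprotonation of the product, and the tert‑butyl ester resists transesterification by ethoxide.

**Step 5**
Reactants: 8 tert‑butyl (Z)‑3‑hydroxy‑2‑(4‑methoxyphenyl)acrylate
Product: 9 tert‑butyl (E)‑3‑chloro‑2‑(4‑methoxyphenyl)acrylate
Conditions: Ph3PCl2, Et3N, MeCN, 0 °C to rt
Reagents that add atoms: dichlorotriphenylphosphorane, ClP(Cl)(c1ccccc1)(c1ccccc1)c1ccccc1
Why: Deoxychlorination of the enol of a β‑dicarbonyl compound by a chlorophosphonium reagent (Piers‑type β‑halo enoate synthesis) runs under basic conditions, so the tert‑butyl ester should survive.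

**Step 6**
Reactants: 5 2‑(4‑bromophenoxy)‑3‑methoxyphenol; 9 tert‑butyl (E)‑3‑chloro‑2‑(4‑methoxyphenyl)acrylate
Product: 10 tert‑butyl (E)‑3‑[2‑(4‑bromophenoxy)‑3‑methoxyphenoxy]‑2‑(4‑methoxyphenyl)acrylate
Conditions: Cs2CO3, DMF, rt to 50 °C
Reagents that add atoms: none
Why: Nucleophilic vinylic substitution (addition–elimination), in which the phenoxide adds to the unhindered β‑carbon to give an aryl‑ and ester‑stabilised carbanion that expels chloride, should form the aryl–O–vinyl bond.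

**Step 7**
Reactants: 10 tert‑butyl (E)‑3‑[2‑(4‑bromophenoxy)‑3‑methoxyphenoxy]‑2‑(4‑methoxyphenyl)acrylate
Product: 12 8‑(4‑bromophenoxy)‑7‑methoxy‑3‑(4‑methoxyphenyl)‑4H‑chromen‑4‑one, via free Z‑acrylic acid 11 (not isolated)
Conditions: TFA, CH2Cl2, 0 °C to rt, N2 sweep; evaporate; then P2O5/MeSO3H (1:10 w/w, Eaton's reagent), ca. 0.05 M, 45 °C; ice water
Reagents that add atoms: none
Why: TFA cleaves the tert‑butyl ester with loss of isobutene, which is swept out before the strongly acidic stage, and Eaton's reagent then converts the acid through its mixed anhydride into an acylium ion, while reversible protonation at the α‑carbon of the push–pull alkene interconverts E and Z so that the Z form, with the carbonyl cis to the aryloxy oxygen, is drained by cyclisation. The closest known reaction type is the acid‑mediated cyclisation of 3‑aryloxyacrylic acids to chromones (Simonis‑type intramolecular Friedel–Crafts acylation). The pyranone ring closes in a 6‑exo mode at the acylium carbon (6‑exo‑dig, or 6‑exo‑trig if the mixed anhydride is the acylating species) by attack of C4a on C4, followed by proton loss and re‑aromatisation. No stereocentre is formed. The step needs site selectivity on the aryloxy ring and chemoselectivity among three arenes: C8 is blocked by the bromophenoxy group, so C4a is the only position ortho to O1 and is activated para by the C7 methoxy group, whereas attack on the bromophenyl ring would need a nine‑membered ring and the anisyl ring cannot be reached. Because the aryl–O–vinyl bond exists before the acid step, a coumarin cannot form.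

**Step 8**
Reactants: 12 8‑(4‑bromophenoxy)‑7‑methoxy‑3‑(4‑methoxyphenyl)‑4H‑chromen‑4‑one
Product: 13 7‑methoxy‑3‑(4‑methoxyphenyl)‑8‑[4‑(4,4,5,5‑tetramethyl‑1,3,2‑dioxaborolan‑2‑yl)phenoxy]‑4H‑chromen‑4‑one
Conditions: B2pin2, Pd(dppf)Cl2 (cat.), KOAc, dioxane, 90 °C
Reagents that add atoms: bis(pinacolato)diboron, CC1(C)OB(OC1(C)C)B1OC(C)(C)C(C)(C)O1
Why: Miyaura borylation of the aryl bromide uses acetate, a base too weak to open the chromone ring.

**Step 9**
Reactants: 14 2‑chloro‑1,3‑dimethoxybenzene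
Product: 16 1‑(3‑chloro‑2‑hydroxy‑4‑methoxyphenyl)ethanone, via dimethoxy ketone 15 (not isolated)
Conditions: AcCl, AlCl3 (3 equiv), CH2Cl2, 0 °C to reflux; aq. HCl
Reagents that add atoms: acetyl chloride, CC(Cl)=O
Why: Friedel–Crafts acylation at one of the two equivalent positions ortho/para to the methoxy groups is followed in the same pot by AlCl3‑mediated, carbonyl‑chelation‑directed cleavage of the ortho methyl ether only.

**Step 10**
Reactants: 16 1‑(3‑chloro‑2‑hydroxy‑4‑methoxyphenyl)ethanone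
Product: 18 8‑chloro‑3‑iodo‑7‑methoxy‑4H‑chromen‑4‑one, via enaminone 17 (not isolated)
Conditions: DMF‑DMA, toluene, 95 °C; evaporate; then I2, CHCl3, rt
Reagents that add atoms: N,N‑dimethylformamide dimethyl acetal, COC(OC)N(C)C; iodine, II
Why: Enaminone formation and iodine‑induced cyclisation with loss of dimethylamine (Gammill 3‑iodochromone synthesis) should turn the chelated 2‑hydroxyl into O1 and place iodine at C3.

**Step 11**
Reactants: 13 the pinacol boronate of step 8; 18 8‑chloro‑3‑iodo‑7‑methoxy‑4H‑chromen‑4‑one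
Product: 19 8‑chloro‑7‑methoxy‑3‑[4‑[[7‑methoxy‑3‑(4‑methoxyphenyl)‑4‑oxo‑4H‑chromen‑8‑yl]oxy]phenyl]‑4H‑chromen‑4‑one
Conditions: Pd(dppf)Cl2 (cat.), aq. Na2CO3, dioxane, 80 °C
Reagents that add atoms: none
Why: Suzuki–Miyaura coupling should be selective because the C3–I bond undergoes oxidative addition far faster than the C8–Cl bond, and the carbonate base is mild enough to spare both pyranone rings.

**Step 12**
Reactants: 19 the trimethyl ether of step 11
Product: 20 Bisoflavolin J, 8‑chloro‑7‑hydroxy‑3‑[4‑[[7‑hydroxy‑3‑(4‑hydroxyphenyl)‑4‑oxo‑4H‑chromen‑8‑yl]oxy]phenyl]‑4H‑chromen‑4‑one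
Conditions: BBr3 (excess), CH2Cl2, −78 °C to rt; MeOH/H2O
Reagents that add atoms: none
Why: Lewis‑acid ether cleavage with BBr3 should remove all three aryl methyl ethers, while the diaryl ether, the aryl chloride and the chromone carbonyls are inert to it.

**Compound list**
1 | 2‑fluoro‑3‑methoxybenzaldehyde | COc1cccc(C=O)c1F | starting material
2 | 4‑bromophenol | Oc1ccc(Br)cc1 | starting material
3 | 2‑(4‑bromophenoxy)‑3‑methoxybenzaldehyde | COc1cccc(C=O)c1Oc1ccc(Br)cc1 | intermediate
4 | 2‑(4‑bromophenoxy)‑3‑methoxyphenyl formate | COc1cccc(OC=O)c1Oc1ccc(Br)cc1 | intermediate (not isolated)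
5 | 2‑(4‑bromophenoxy)‑3‑methoxyphenol | COc1cccc(O)c1Oc1ccc(Br)cc1 | intermediate
6 | 4‑methoxyphenylacetic acid | COc1ccc(CC(=O)O)cc1 | starting material
7 | tert‑butyl 2‑(4‑methoxyphenyl)acetate | COc1ccc(CC(=O)OC(C)(C)C)cc1 | intermediate
8 | tert‑butyl (Z)‑3‑hydroxy‑2‑(4‑methoxyphenyl)acrylate (enol of the α‑formyl ester) | COc1ccc(/C(=C/O)C(=O)OC(C)(C)C)cc1 | intermediate
9 | tert‑butyl (E)‑3‑chloro‑2‑(4‑methoxyphenyl)acrylate | COc1ccc(/C(=C\Cl)C(=O)OC(C)(C)C)cc1 | intermediate
10 | tert‑butyl (E)‑3‑[2‑(4‑bromophenoxy)‑3‑methoxyphenoxy]‑2‑(4‑methoxyphenyl)acrylate | COc1ccc(/C(=C\Oc2cccc(OC)c2Oc2ccc(Br)cc2)C(=O)OC(C)(C)C)cc1 | intermediate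
11 | (Z)‑3‑[2‑(4‑bromophenoxy)‑3‑methoxyphenoxy]‑2‑(4‑methoxyphenyl)acrylic acid | COc1ccc(/C(=C/Oc2cccc(OC)c2Oc2ccc(Br)cc2)C(=O)O)cc1 | intermediate (not isolated)
12 | 8‑(4‑bromophenoxy)‑7‑methoxy‑3‑(4‑methoxyphenyl)‑4H‑chromen‑4‑one | COc1ccc(-c2coc3c(Oc4ccc(Br)cc4)c(OC)ccc3c2=O)cc1 | intermediate
13 | 7‑methoxy‑3‑(4‑methoxyphenyl)‑8‑[4‑(4,4,5,5‑tetramethyl‑1,3,2‑dioxaborolan‑2‑yl)phenoxy]‑4H‑chromen‑4‑one | COc1ccc(-c2coc3c(Oc4ccc(B5OC(C)(C)C(C)(C)O5)cc4)c(OC)ccc3c2=O)cc1 | intermediate
14 | 2‑chloro‑1,3‑dimethoxybenzene | COc1cccc(OC)c1Cl | starting material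
15 | 1‑(3‑chloro‑2,4‑dimethoxyphenyl)ethanone | COc1ccc(C(C)=O)c(OC)c1Cl | intermediate (not isolated)
16 | 1‑(3‑chloro‑2‑hydroxy‑4‑methoxyphenyl)ethanone | COc1ccc(C(C)=O)c(O)c1Cl | intermediate
17 | (E)‑1‑(3‑chloro‑2‑hydroxy‑4‑methoxyphenyl)‑3‑(dimethylamino)prop‑2‑en‑1‑one | COc1ccc(C(=O)/C=C/N(C)C)c(O)c1Cl | intermediate (not isolated)
18 | 8‑chloro‑3‑iodo‑7‑methoxy‑4H‑chromen‑4‑one | COc1ccc2c(=O)c(I)coc2c1Cl | intermediate
19 | 8‑chloro‑7‑methoxy‑3‑[4‑[[7‑methoxy‑3‑(4‑methoxyphenyl)‑4‑oxo‑4H‑chromen‑8‑yl]oxy]phenyl]‑4H‑chromen‑4‑one | COc1ccc(-c2coc3c(Oc4ccc(-c5coc6c(Cl)c(OC)ccc6c5=O)cc4)c(OC)ccc3c2=O)cc1 | intermediate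
20 | Bisoflavolin J | O=c1c(-c2ccc(Oc3c(O)ccc4c(=O)c(-c5ccc(O)cc5)coc34)cc2)coc2c(Cl)c(O)ccc12 | target

**Step count and risks**
Total steps: 12. Longest linear sequence: 8 steps (steps 3, 4, 5, 6, 7, 8, 11, 12, from 4‑methoxyphenylacetic acid 6).

Most likely to fail, in this order:

Step 7. In the strong acid the aryl vinyl ether may fragment (protonation at the α‑carbon, then loss of the phenol), or the acylium may be intercepted intermolecularly before it closes the ring. The fallback sets out from phenol 5 and acid 6 and comes back at 12. Phenol 5 is acylated with 6 in BF3·OEt2 at 85 °C, ortho to the chelating hydroxyl and para to the methoxy group, to give the deoxybenzoin 1‑[3‑(4‑bromophenoxy)‑2‑hydroxy‑4‑methoxyphenyl]‑2‑(4‑methoxyphenyl)ethanone F1. Heating F1 with DMF‑DMA inserts the C2 carbon through the enaminone (E)‑1‑[3‑(4‑bromophenoxy)‑2‑hydroxy‑4‑methoxyphenyl]‑3‑(dimethylamino)‑2‑(4‑methoxyphenyl)prop‑2‑en‑1‑one F2, which closes at O1–C2 with loss of dimethylamine to give chromone 12.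

Step 6. Addition of the hindered, ortho‑aryloxy phenoxide to the α‑aryl acrylate may be slow, so that hydrolysis of the vinyl chloride back to the enol by adventitious water competes. The fallback sets out from 5 and comes back at 10, and it makes the Cα–aryl bond last instead of the O–vinyl bond. DABCO‑catalysed oxa‑Michael addition of 5 to tert‑butyl propiolate gives tert‑butyl (E)‑3‑[2‑(4‑bromophenoxy)‑3‑methoxyphenoxy]acrylate F3. NIS and acetic acid add across the enol‑ether double bond to give tert‑butyl 3‑acetoxy‑3‑[2‑(4‑bromophenoxy)‑3‑methoxyphenoxy]‑2‑iodopropanoate F4 (mixture of racemic diastereomers, not isolated). Triethylamine eliminates acetic acid from F4 to give tert‑butyl (Z)‑3‑[2‑(4‑bromophenoxy)‑3‑methoxyphenoxy]‑2‑iodoacrylate F5. Suzuki coupling of F5 with 4‑methoxyphenylboronic acid near room temperature, where the vinyl iodide reacts before the aryl bromide, gives 10 with retention of geometry.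

Step 12. Cleavage of three methyl ethers on a poorly soluble bis‑chromone may stall at partly methylated stages, and forcing may degrade the pyranone rings. The fallback sets out from 12 and 18 and comes back at 20, and it moves the demethylation to the small fragments. BBr3 converts 12 into 8‑(4‑bromophenoxy)‑7‑hydroxy‑3‑(4‑hydroxyphenyl)‑4H‑chromen‑4‑one F6 and 18 into 8‑chloro‑7‑hydroxy‑3‑iodo‑4H‑chromen‑4‑one F7. Miyaura borylation of F6 gives 7‑hydroxy‑3‑(4‑hydroxyphenyl)‑8‑[4‑(4,4,5,5‑tetramethyl‑1,3,2‑dioxaborolan‑2‑yl)phenoxy]‑4H‑chromen‑4‑one F8. Suzuki coupling of F8 with F7, with extra carbonate for the free phenols, gives 20 directly.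

**Further compounds**
F1 | step 7 | 1‑[3‑(4‑bromophenoxy)‑2‑hydroxy‑4‑methoxyphenyl]‑2‑(4‑methoxyphenyl)ethanone | COc1ccc(CC(=O)c2ccc(OC)c(Oc3ccc(Br)cc3)c2O)cc1
F2 | step 7 | (E)‑1‑[3‑(4‑bromophenoxy)‑2‑hydroxy‑4‑methoxyphenyl]‑3‑(dimethylamino)‑2‑(4‑methoxyphenyl)prop‑2‑en‑1‑one | COc1ccc(/C(=C\N(C)C)C(=O)c2ccc(OC)c(Oc3ccc(Br)cc3)c2O)cc1
F3 | step 6 | tert‑butyl (E)‑3‑[2‑(4‑bromophenoxy)‑3‑methoxyphenoxy]acrylate | CC(C)(C)OC(=O)/C=C/Oc1cccc(OC)c1Oc1ccc(Br)cc1
F4 | step 6 | tert‑butyl 3‑acetoxy‑3‑[2‑(4‑bromophenoxy)‑3‑methoxyphenoxy]‑2‑iodopropanoate (mixture of racemic diastereomers) | CC(=O)OC(Oc1cccc(OC)c1Oc1ccc(Br)cc1)C(I)C(=O)OC(C)(C)C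
F5 | step 6 | tert‑butyl (Z)‑3‑[2‑(4‑bromophenoxy)‑3‑methoxyphenoxy]‑2‑iodoacrylate | CC(C)(C)OC(=O)/C(I)=C/Oc1cccc(OC)c1Oc1ccc(Br)cc1
F6 | step 12 | 8‑(4‑bromophenoxy)‑7‑hydroxy‑3‑(4‑hydroxyphenyl)‑4H‑chromen‑4‑one | O=c1c(-c2ccc(O)cc2)coc2c(Oc3ccc(Br)cc3)c(O)ccc12
F7 | step 12 | 8‑chloro‑7‑hydroxy‑3‑iodo‑4H‑chromen‑4‑one | O=c1c(I)coc2c(Cl)c(O)ccc12
F8 | step 12 | 7‑hydroxy‑3‑(4‑hydroxyphenyl)‑8‑[4‑(4,4,5,5‑tetramethyl‑1,3,2‑dioxaborolan‑2‑yl)phenoxy]‑4H‑chromen‑4‑one | O=c1c(-c2ccc(O)cc2)coc2c(Oc3ccc(B4OC(C)(C)C(C)(C)O4)cc3)c(O)ccc12
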